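**Plan**

1. Retrosynthetic cuts: the C8–O tiglate ester; then, in one operation, the lactone bond O6–C12 and the ring bond C6–C7, which is shared by the ten-membered carbocycle (C1–C10) and the five-membered lactone (O–C6–C7–C11–C12); then C3(=O)/C6(HO) back to a furan; the C2–C3 bond (Heck); the C7–C11 bond and the C7–C8 epoxide.
2. Enabling feature: C13–C11(–C12O2)=C7 is a 2-carboxy-allyl unit flanked by O-bearing C6 and C8. Closing C6–C7 by allylation copies, in umpoled form, the ring-closing bond of germacrane biosynthesis (farnesyl C1→C10, loss of a C13 proton). The Z-C3(=O)–C4(Me)=C5–C6(O) array is an oxidised 2-substituted 3-methylfuran, which stores the 4Z geometry.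
3. Forward: (R)-linalool (C1, C2, C7–C10, C14) → C7 aldehyde; Heck with 2-bromo-3-methylfuran (C3–C6, C15); α-chlorination, propiolate-derived vinylalane (C11–C13), epoxide; SN2′ silyl-chloride opening; furan → Z-4-oxo-enal; Cr(II) allylation closes the carbocycle and then the lactone; desilylation; tigloylation.
4. Stereochemistry: C10 is bought; C8 is set by organocatalytic chlorination and inverted on epoxide closure; C6 and C7 are relayed from C8 in the ring-closing chair; 1E comes from the Heck step and 4Z from the furan ring.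

Key step: step 8

Remark: 2-bromo-3-methylfuran is taken as a commercial building block (otherwise one step from 3-methylfuran and NBS); atom labels C1–C15 are the germacrane labels of the target.

**Step 1**
Reactants: 1 (R)-(−)-linalool
Product: 2 (3R)-3,7-dimethyl-3-(triethylsilyloxy)octa-1,6-diene
Conditions: TESOTf, 2,6-lutidine, CH2Cl2, −78 → 0 °C
Reagents that add atoms: triethylsilyl trifluoromethanesulfonate, CC[Si](CC)(CC)OS(=O)(=O)C(F)(F)F
Why: Silyl triflate silylation of a hindered tertiary alcohol; the ether prevents lactol formation with the C7 aldehyde made next and allows enamine catalysis in step 4.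

**Step 2**
Reactants: 2 (3R)-3,7-dimethyl-3-(triethylsilyloxy)octa-1,6-diene
Product: 3 (4R)-4-methyl-4-(triethylsilyloxy)hex-5-enal
Conditions: O3, CH2Cl2, −78 °C, Sudan Red end point; then PPh3, −78 → 20 °C
Reagents that add atoms: ozone, [O-][O+]=O
Why: Chemoselective ozonolysis with reductive work-up, because the electron-rich trisubstituted alkene reacts far faster than the hindered vinyl group on the quaternary carbon.

**Step 3**
Reactants: 3 (4R)-4-methyl-4-(triethylsilyloxy)hex-5-enal; 4 2-bromo-3-methylfuran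
Product: 5 (4R,5E)-4-methyl-6-(3-methylfuran-2-yl)-4-(triethylsilyloxy)hex-5-enal
Conditions: Pd2(dba)3 (2.5 mol%), [HP(t-Bu)3]BF4 (10 mol%), Cy2NMe, dioxane, 60 °C
Reagents that add atoms: none
Why: Mizoroki–Heck reaction in which furyl–Pd adds to the terminal CH2 (C2) and β-hydride elimination can only go toward C2 because C10 is quaternary, giving the conjugated 1E alkene, while the tertiary amine base leaves the aldehyde untouched.

**Step 4**
Reactants: 5 (4R,5E)-4-methyl-6-(3-methylfuran-2-yl)-4-(triethylsilyloxy)hex-5-enal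
Product: 6 (2S,4R,5E)-2-chloro-4-methyl-6-(3-methylfuran-2-yl)-4-(triethylsilyloxy)hex-5-enal
Conditions: NCS, 2,5-diphenylpyrrolidine (10 mol%, the enantiomer that gives the 2S chloride), CH2Cl2, 0 °C; pentane filtration, used crude
Reagents that add atoms: N-chlorosuccinimide, O=C1CCC(=O)N1Cl
Why: Enamine-catalysed α-chlorination of an aldehyde in which the C2-symmetric pyrrolidine shields one enamine face and sets C8 as the S chloride, which is used at once because it is configurationally labile.

**Step 5**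
Reactants: 6 (2S,4R,5E)-2-chloro-4-methyl-6-(3-methylfuran-2-yl)-4-(triethylsilyloxy)hex-5-enal; 7 methyl propiolate
Product: 9 vinyl epoxide methyl 2-[(2R,3R)-3-[(2R,3E)-2-methyl-4-(3-methylfuran-2-yl)-2-(triethylsilyloxy)but-3-en-1-yl]oxiran-2-yl]prop-2-enoate, via anti-chlorohydrin 8 (not isolated)
Conditions: 7, DIBAL-H, NMO, THF, 0 °C; then 6, −40 → 0 °C; Rochelle salt; crude 8, Cs2CO3, MeCN, 0 °C
Reagents that add atoms: none
Why: Hydroalumination of the propiolate gives the α-(methoxycarbonyl)vinylalane, which adds to the α-chloro aldehyde in the polar Felkin-type (anti) sense, and carbonate then closes the trans-epoxide by intramolecular SN2 displacement with inversion at C8, which becomes 8R (C7 is not retained later).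

**Step 6**
Reactants: 9 vinyl epoxide methyl 2-[(2R,3R)-3-[(2R,3E)-2-methyl-4-(3-methylfuran-2-yl)-2-(triethylsilyloxy)but-3-en-1-yl]oxiran-2-yl]prop-2-enoate
Product: 10 methyl (2Z,4R,6R,7E)-2-(chloromethyl)-6-methyl-8-(3-methylfuran-2-yl)-4,6-bis(triethylsilyloxy)octa-2,7-dienoate
Conditions: TESCl, n-Bu4NCl (10 mol%), 2,6-di-tert-butylpyridine (10 mol%), CH2Cl2, 0 → 25 °C
Reagents that add atoms: chlorotriethylsilane, CC[Si](Cl)(CC)CC
Why: Halide-catalysed insertion of a silyl chloride into an epoxide, run in the SN2′ mode: chloride adds to the acrylate terminus C13, the C7–O bond breaks and the C8 oxygen is silylated with its configuration kept, so that no free C8 alkoxide can lactonise; the C7=C11 geometry and any C7–Cl regioisomer do not matter because both give the same allylchromium.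

**Step 7**
Reactants: 10 methyl (2Z,4R,6R,7E)-2-(chloromethyl)-6-methyl-8-(3-methylfuran-2-yl)-4,6-bis(triethylsilyloxy)octa-2,7-dienoate
Product: 11 methyl (2Z,4R,6R,7E,10Z)-2-(chloromethyl)-6,10-dimethyl-9,12-dioxo-4,6-bis(triethylsilyloxy)dodeca-2,7,10-trienoate
Conditions: NBS (1.05 equiv), NaHCO3, acetone/H2O 10:1, −20 °C, dark; used at once
Reagents that add atoms: water, O
Why: Oxidative ring opening of a 2,3-disubstituted furan (bromination at the free α-position, hydration, loss of HBr) gives the cis-4-oxo-2-enal, so the 4Z geometry comes from the ring, and the buffered cold conditions should avoid Z→E isomerisation and spare the allylic chloride and silyl ethers.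

**Step 8**
Reactants: 11 methyl (2Z,4R,6R,7E,10Z)-2-(chloromethyl)-6,10-dimethyl-9,12-dioxo-4,6-bis(triethylsilyloxy)dodeca-2,7,10-trienoate
Product: 13 lactone 8β,10α-bis(triethylsilyloxy)-3-oxogermacra-1E,4Z,11(13)-trien-6α,12-olide, via hydroxy ester 12 (not isolated)
Conditions: CrCl2 (6 equiv), LiI (10 mol%), THF/DMF 4:1, 25 °C, syringe-pump addition of 11 (final 2 mM); aq. NH4Cl
Reagents that add atoms: none
Why: Cr(II) inserts into the allylic C13–Cl bond and the resulting σ-allylchromium(III) adds through its γ-carbon C7 to the Cr-bound C6 aldehyde in a six-membered Zimmerman–Traxler chair (SE2′ allylation), the C11=C13 methylene arising by allylic transposition; the closest known reaction type is the intramolecular Nozaki–Hiyama allylation of ω-formyl 2-(halomethyl)enoates, which is known to close ten-membered germacranolide rings. The carbocycle closes by C6–C7 bond formation as a ring trans-fused to the chair (C5 and C8 both pseudo-equatorial), and the lactone then closes by 5-exo-trig acyl substitution of the C6 chromium alkoxide on the C12 methyl ester. The anti relation C6/C7 (trans-lactone, H6β/H7α) comes from the chair with C8 equatorial, and the absolute sense is relayed from C8: H8 eclipses the ester-bearing C11 (A1,3 strain), the ring-forming C8–C9 bond lies anti to the forming bond (which avoids a g+/g− turn between C5 and C9 in the nascent ring) and the silyloxy group sits outside. The step needs aldehyde-over-ketone selectivity, which the organochromium provides, and needs the allylic chloride to react before the oxo-enal is reduced, which slow addition at high dilution is meant to secure; 4Z survives because no acid or base is present.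

**Step 9**
Reactants: 13 lactone 8β,10α-bis(triethylsilyloxy)-3-oxogermacra-1E,4Z,11(13)-trien-6α,12-olide
Product: 14 8β,10α-dihydroxy-3-oxogermacra-1E,4Z,11(13)-trien-6α,12-olide
Conditions: HF·pyridine, pyridine, THF, 0 → 20 °C
Reagents that add atoms: none
Why: Fluoride cleavage of both triethylsilyl ethers under buffered, weakly acidic conditions that should leave the α-methylene lactone, the dienone and the tertiary allylic alcohol intact.

**Step 10**
Reactants: 14 8β,10α-dihydroxy-3-oxogermacra-1E,4Z,11(13)-trien-6α,12-olide; 15 tigloyl chloride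
Product: 16 eupaheliangolide A
Conditions: 15 (1.5 equiv), pyridine, DMAP (10 mol%), CH2Cl2, 0 °C
Reagents that add atoms: none
Why: DMAP-catalysed acylation of the secondary 8β-OH with an acid chloride, the tertiary 10α-OH being unreactive under these conditions and the E geometry of the tiglate being retained.

**Compound list**

1 | (R)-(−)-linalool, (3R)-3,7-dimethylocta-1,6-dien-3-ol | C=C[C@](C)(O)CCC=C(C)C | starting material
2 | (3R)-3,7-dimethyl-3-(triethylsilyloxy)octa-1,6-diene | C=C[C@](C)(O[Si](CC)(CC)CC)CCC=C(C)C | intermediate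
3 | (4R)-4-methyl-4-(triethylsilyloxy)hex-5-enal | C=C[C@](C)(O[Si](CC)(CC)CC)CCC=O | intermediate
4 | 2-bromo-3-methylfuran | Cc1ccoc1Br | starting material
5 | (4R,5E)-4-methyl-6-(3-methylfuran-2-yl)-4-(triethylsilyloxy)hex-5-enal | Cc1ccoc1/C=C/[C@](C)(O[Si](CC)(CC)CC)CCC=O | intermediate
6 | (2S,4R,5E)-2-chloro-4-methyl-6-(3-methylfuran-2-yl)-4-(triethylsilyloxy)hex-5-enal | Cc1ccoc1/C=C/[C@](C)(O[Si](CC)(CC)CC)C[C@H](Cl)C=O | intermediate
7 | methyl propiolate | C#CC(=O)OC | starting material
8 | methyl (3R,4S,6R,7E)-4-chloro-3-hydroxy-6-methyl-2-methylidene-8-(3-methylfuran-2-yl)-6-(triethylsilyloxy)oct-7-enoate (anti-chlorohydrin) | Cc1ccoc1/C=C/[C@](C)(O[Si](CC)(CC)CC)C[C@H](Cl)[C@H](O)C(=C)C(=O)OC | intermediate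
9 | methyl 2-[(2R,3R)-3-[(2R,3E)-2-methyl-4-(3-methylfuran-2-yl)-2-(triethylsilyloxy)but-3-en-1-yl]oxiran-2-yl]prop-2-enoate | Cc1ccoc1/C=C/[C@](C)(O[Si](CC)(CC)CC)C[C@@H](O2)[C@H]2C(=C)C(=O)OC | intermediate
10 | methyl (2Z,4R,6R,7E)-2-(chloromethyl)-6-methyl-8-(3-methylfuran-2-yl)-4,6-bis(triethylsilyloxy)octa-2,7-dienoate | Cc1ccoc1/C=C/[C@](C)(O[Si](CC)(CC)CC)C[C@@H](O[Si](CC)(CC)CC)/C=C(\CCl)C(=O)OC | intermediate
11 | methyl (2Z,4R,6R,7E,10Z)-2-(chloromethyl)-6,10-dimethyl-9,12-dioxo-4,6-bis(triethylsilyloxy)dodeca-2,7,10-trienoate | O=C/C=C(/C)C(=O)/C=C/[C@](C)(O[Si](CC)(CC)CC)C[C@@H](O[Si](CC)(CC)CC)/C=C(\CCl)C(=O)OC | intermediate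
12 | methyl 6α-hydroxy-3-oxo-8β,10α-bis(triethylsilyloxy)germacra-1E,4Z,11(13)-trien-12-oate (7α-H; Cr(III) alkoxide in the flask) | C=C(C(=O)OC)[C@H]1[C@H](O)/C=C(/C)C(=O)/C=C/[C@](C)(O[Si](CC)(CC)CC)C[C@H]1O[Si](CC)(CC)CC | intermediate
13 | 8β,10α-bis(triethylsilyloxy)-3-oxogermacra-1E,4Z,11(13)-trien-6α,12-olide (7α-H) | C=C1C(=O)O[C@@H]2/C=C(/C)C(=O)/C=C/[C@](C)(O[Si](CC)(CC)CC)C[C@@H](O[Si](CC)(CC)CC)[C@@H]12 | intermediate
14 | 8β,10α-dihydroxy-3-oxogermacra-1E,4Z,11(13)-trien-6α,12-olide (7α-H) | C=C1C(=O)O[C@@H]2/C=C(/C)C(=O)/C=C/[C@](C)(O)C[C@@H](O)[C@@H]12 | intermediate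
15 | tigloyl chloride, (2E)-2-methylbut-2-enoyl chloride | C/C=C(\C)C(=O)Cl | starting material
16 | eupaheliangolide A, 8β-tigloyloxy-10α-hydroxy-3-oxogermacra-1E,4Z,11(13)-trien-6α,12-olide (6R,7R,8R,10R) | C=C1C(=O)O[C@@H]2/C=C(/C)C(=O)/C=C/[C@](C)(O)C[C@@H](OC(=O)/C(C)=C/C)[C@@H]12 | target

**Step count and risks**

Total steps: 10. Longest linear sequence: 10 (from (R)-linalool).

Steps most likely to fail:

Step 8. The allylchromium may attack the other face of C7, with the C8–O bond rather than the C8–C9 bond anti to the forming bond, which would give the 6,7-bis-epimeric trans-lactone and cannot be corrected after ring closure. Erosion by a cis-fused closure or by one-electron reduction of the 4-oxo-enal is also possible. The fallback sets out from aldehyde 5 and comes back at target 16: it makes the C8-epimeric series and corrects C8 only at the end. Chlorination with the enantiomeric pyrrolidine gives (2R)-chloro aldehyde F1. Vinylalane addition and carbonate closure as in step 5 give anti-chlorohydrin F2 and then trans-epoxide F3. Silyl chloride opening as in step 6 gives the (4S)-silyloxy allylic chloride F4, and furan oxidation as in step 7 gives oxo-enal F5. Cr(II) closure in the same facial sense, via hydroxy ester F6, should then give the 8α-silyloxy 6α,12-olide F7 with the natural C6/C7 configuration. HF·pyridine gives the 8α,10α-diol F8, and Mitsunobu esterification (tiglic acid, PPh3, DIAD, toluene, 0 °C) installs the tiglate with inversion at C8 to give 16.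

Step 6. Chloride may open the silyl-activated epoxide at C8, or adventitious HCl may ionise the furyl-allylic tertiary silyl ether, so that the transposed allylic chloride is not formed cleanly. The fallback sets out from epoxide 9 and comes back at lactone 13: it separates C–O cleavage from O-protection and uses the bromide. Buffered LiBr/AcOH (THF, 0 °C) opens 9 in the SN2′ sense to the δ-hydroxy allylic bromide F9 (C8 cis to CH2Br, so it cannot lactonise). Immediate silylation (TESOTf, 2,6-lutidine, −78 °C) gives bis-silyl bromide F10. NBS oxidation as in step 7 gives oxo-enal bromide F11, which is cyclised with CrCl2 as in step 8 to 13.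

Step 3. The enolisable aldehyde may undergo aldol condensation under the basic Heck conditions, and migratory insertion into the vinyl group next to the quaternary silyloxy carbon may be slow. The fallback sets out from silyl ether 2 and comes back at aldehyde 5: the aldehyde is kept masked as an epoxide during the coupling. mCPBA (NaHCO3, CH2Cl2, 0 °C) gives the 6,7-epoxide F12 (both epimers). The Heck reaction with 4 under more forcing conditions gives furyl epoxide F13, and periodic acid (THF/H2O, 0 °C) cleaves the epoxide to 5.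

**Further compounds**

F1 | step 8 | (2R,4R,5E)-2-chloro-4-methyl-6-(3-methylfuran-2-yl)-4-(triethylsilyloxy)hex-5-enal | Cc1ccoc1/C=C/[C@](C)(O[Si](CC)(CC)CC)C[C@@H](Cl)C=O
F2 | step 8 | methyl (3S,4R,6R,7E)-4-chloro-3-hydroxy-6-methyl-2-methylidene-8-(3-methylfuran-2-yl)-6-(triethylsilyloxy)oct-7-enoate | Cc1ccoc1/C=C/[C@](C)(O[Si](CC)(CC)CC)C[C@@H](Cl)[C@@H](O)C(=C)C(=O)OC
F3 | step 8 | methyl 2-[(2S,3S)-3-[(2R,3E)-2-methyl-4-(3-methylfuran-2-yl)-2-(triethylsilyloxy)but-3-en-1-yl]oxiran-2-yl]prop-2-enoate | Cc1ccoc1/C=C/[C@](C)(O[Si](CC)(CC)CC)C[C@H](O2)[C@@H]2C(=C)C(=O)OC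
F4 | step 8 | methyl (2Z,4S,6R,7E)-2-(chloromethyl)-6-methyl-8-(3-methylfuran-2-yl)-4,6-bis(triethylsilyloxy)octa-2,7-dienoate | Cc1ccoc1/C=C/[C@](C)(O[Si](CC)(CC)CC)C[C@H](O[Si](CC)(CC)CC)/C=C(\CCl)C(=O)OC
F5 | step 8 | methyl (2Z,4S,6R,7E,10Z)-2-(chloromethyl)-6,10-dimethyl-9,12-dioxo-4,6-bis(triethylsilyloxy)dodeca-2,7,10-trienoate | O=C/C=C(/C)C(=O)/C=C/[C@](C)(O[Si](CC)(CC)CC)C[C@H](O[Si](CC)(CC)CC)/C=C(\CCl)C(=O)OC
F6 | step 8 | methyl 6α-hydroxy-3-oxo-8α,10α-bis(triethylsilyloxy)germacra-1E,4Z,11(13)-trien-12-oate (7α-H) | C=C(C(=O)OC)[C@H]1[C@H](O)/C=C(/C)C(=O)/C=C/[C@](C)(O[Si](CC)(CC)CC)C[C@@H]1O[Si](CC)(CC)CC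
F7 | step 8 | 8α,10α-bis(triethylsilyloxy)-3-oxogermacra-1E,4Z,11(13)-trien-6α,12-olide (7α-H) | C=C1C(=O)O[C@@H]2/C=C(/C)C(=O)/C=C/[C@](C)(O[Si](CC)(CC)CC)C[C@H](O[Si](CC)(CC)CC)[C@@H]12
F8 | step 8 | 8α,10α-dihydroxy-3-oxogermacra-1E,4Z,11(13)-trien-6α,12-olide (7α-H) | C=C1C(=O)O[C@@H]2/C=C(/C)C(=O)/C=C/[C@](C)(O)C[C@H](O)[C@@H]12
F9 | step 6 | methyl (2Z,4R,6R,7E)-2-(bromomethyl)-4-hydroxy-6-methyl-8-(3-methylfuran-2-yl)-6-(triethylsilyloxy)octa-2,7-dienoate | Cc1ccoc1/C=C/[C@](C)(O[Si](CC)(CC)CC)C[C@@H](O)/C=C(\CBr)C(=O)OC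
F10 | step 6 | methyl (2Z,4R,6R,7E)-2-(bromomethyl)-6-methyl-8-(3-methylfuran-2-yl)-4,6-bis(triethylsilyloxy)octa-2,7-dienoate | Cc1ccoc1/C=C/[C@](C)(O[Si](CC)(CC)CC)C[C@@H](O[Si](CC)(CC)CC)/C=C(\CBr)C(=O)OC
F11 | step 6 | methyl (2Z,4R,6R,7E,10Z)-2-(bromomethyl)-6,10-dimethyl-9,12-dioxo-4,6-bis(triethylsilyloxy)dodeca-2,7,10-trienoate | O=C/C=C(/C)C(=O)/C=C/[C@](C)(O[Si](CC)(CC)CC)C[C@@H](O[Si](CC)(CC)CC)/C=C(\CBr)C(=O)OC
F12 | step 3 | triethyl{[(3R)-5-(3,3-dimethyloxiran-2-yl)-3-methylpent-1-en-3-yl]oxy}silane (both epoxide epimers) | C=C[C@](C)(O[Si](CC)(CC)CC)CCC1OC1(C)C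
F13 | step 3 | triethyl{[(1E,3R)-5-(3,3-dimethyloxiran-2-yl)-3-methyl-1-(3-methylfuran-2-yl)pent-1-en-3-yl]oxy}silane (both epoxide epimers) | Cc1ccoc1/C=C/[C@](C)(O[Si](CC)(CC)CC)CCC1OC1(C)C
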